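**Retrosynthetic overview**
1. Target 10 ⇐ hydroxide opening of the aryl lactone in tricycle 9; the dihydrocoumarin ring masks both the CO2H and the C5 phenol until the end.
2. Chromanone ring (formed last) ⇐ C4–C3 bond from aldehyde 8: the formyl carbon, turned into an acyl anion equivalent by a carbene, adds to the internal carbon of an unactivated alkene; C3 is set in this step.
3. Ether 8 ⇐ Mitsunobu inversion of phenol 6 with (R)-but-3-en-2-ol 7, which fixes C2.
4. Dihydrocoumarin ring (formed first) ⇐ enantioselective oxidative carbene-catalysed [3+3] annulation of phenol 4 with (E)-hex-2-enal 5, which sets the benzylic centre.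
5. 4 ⇐ C-prenylation of symmetric 2 ⇐ chelation-controlled bis-demethylation of 2,4,6-trimethoxybenzaldehyde 1; symmetry leaves one possible site in every later ring substitution.

Assumption: the (5aS,10bR) antipode of the aminoindanol triazolium salt is taken to give the 4R lactone in step 3; if a test run shows 4S, its mirror image (also sold) is used with no other change.

**Step 1**
Reactants: 1 2,4,6-trimethoxybenzaldehyde
Product: 2 2,6-dihydroxy-4-methoxybenzaldehyde
Conditions: AlCl3 (4 equiv), PhCl, 80 °C; then ice-cold 2 M HCl
Reagents that add atoms: none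
Why: AlCl3 chelates between the formyl oxygen and each ortho methoxy oxygen, so chloride removes only the two ortho methyl groups and the unchelated para methoxy survives (chelation-controlled Lewis-acid aryl methyl ether cleavage); no stereocentre is formed.

**Step 2**
Reactants: 2 2,6-dihydroxy-4-methoxybenzaldehyde; 3 1-bromo-3-methylbut-2-ene (prenyl bromide)
Product: 4 2,6-dihydroxy-4-methoxy-3-(3-methylbut-2-en-1-yl)benzaldehyde
Conditions: 3 (1.0 equiv), 10% aq. KOH (1.1 equiv), 0 °C → rt; acidify to pH 4
Reagents that add atoms: none
Why: In water the ambident phenoxide of this formylphloroglucinol-type ring reacts with the soft allylic bromide on carbon rather than oxygen (C-prenylation, a Friedel–Crafts-type allylation of a phenoxide), and because C3 and C5 are equivalent the mono-adduct is a single compound (modest yield expected, 2 recovered); no stereocentre is formed.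

**Step 3**
Reactants: 4 2,6-dihydroxy-4-methoxy-3-(3-methylbut-2-en-1-yl)benzaldehyde; 5 (E)-hex-2-enal
Product: 6 (4R)-7-hydroxy-5-methoxy-6-(3-methylbut-2-en-1-yl)-2-oxo-4-propyl-3,4-dihydro-2H-chromene-8-carbaldehyde
Conditions: 5 (1.5 equiv), (5aS,10bR)-2-(2,4,6-trimethylphenyl)-5a,10b-dihydro-4H,6H-indeno[2,1-b][1,2,4]triazolo[4,3-d][1,4]oxazin-2-ium tetrafluoroborate (10 mol%), DBU (1,8-diazabicyclo[5.4.0]undec-7-ene, 1.0 equiv), 3,3',5,5'-tetra-tert-butyl-4,4'-diphenoquinone (1.2 equiv), THF, rt
Reagents that add atoms: none
Why: Oxidative NHC-catalysed [3+3] annulation (Michael addition–lactonisation): the carbene adds to the unhindered enal, the diphenoquinone oxidises the adduct to an α,β-unsaturated acyl azolium, the only free ring carbon of the phenoxide attacks its β-carbon on the face left open by the aminoindane wall to set the benzylic centre as R, and the neighbouring phenoxide oxygen closes the dihydrocoumarin ring and releases the carbene, while the resident formyl group, flanked by two ortho oxygens and deactivated as a vinylogous carboxylate, does not compete for the bulky N-mesityl carbene.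

**Step 4**
Reactants: 6 (4R)-7-hydroxy-5-methoxy-6-(3-methylbut-2-en-1-yl)-2-oxo-4-propyl-3,4-dihydro-2H-chromene-8-carbaldehyde; 7 (R)-but-3-en-2-ol
Product: 8 (4R)-7-[(2S)-but-3-en-2-yloxy]-5-methoxy-6-(3-methylbut-2-en-1-yl)-2-oxo-4-propyl-3,4-dihydro-2H-chromene-8-carbaldehyde
Conditions: 7 (1.5 equiv), PPh3 (1.5 equiv), DIAD (1.5 equiv), toluene, 0 °C → rt
Reagents that add atoms: none
Why: Mitsunobu etherification: the one remaining phenol, acidified by the ortho formyl group, displaces the oxyphosphonium group of the alcohol by SN2 with inversion, so the R carbinol becomes the S aryl ether carbon that will be C2 of the chromanone.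

**Step 5**
Reactants: 8 (4R)-7-[(2S)-but-3-en-2-yloxy]-5-methoxy-6-(3-methylbut-2-en-1-yl)-2-oxo-4-propyl-3,4-dihydro-2H-chromene-8-carbaldehyde
Product: 10 (3R)-3-[(2S,3S)-5-hydroxy-7-methoxy-2,3-dimethyl-8-(3-methylbut-2-en-1-yl)-4-oxo-3,4-dihydro-2H-chromen-6-yl]hexanoic acid, via chromanone lactone 9 (not isolated)
Conditions: 3-(2,4,6-trimethylphenyl)-5,6,7,8-tetrahydro-4H-cyclohepta[d][1,3]thiazol-3-ium perchlorate (20 mol%), DBU (40 mol%), 1,4-dioxane, 100 °C; then 0 °C, LiOH·H2O (4 equiv), THF/H2O, 0 °C → rt; cold 1 M HCl to pH 3
Reagents that add atoms: lithium hydroxide, [Li+].[OH-] (its oxygen becomes the carboxyl OH)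
Why: Proposed new method: the carbene adds to the formyl group to give the Breslow enaminol (acyl anion equivalent), whose nucleophilic carbon bonds to the internal carbon of the tethered unactivated alkene while its OH proton passes to the terminal CH2 in a concerted five-centre transition state, closing the six-membered ring with the C2 methyl pseudo-equatorial to avoid a 1,3-diaxial clash with the azolium on the forming C4, so the new C3 methyl comes out trans (3S), which is also the thermodynamic isomer at this one epimerisable centre under DBU; the closest known reaction type is the NHC-catalysed intramolecular hydroacylation of unactivated alkenes in 2-allyloxybenzaldehydes to 3-methylchroman-4-ones, here extended to an α-branched allyl ether on a fully substituted ring, after which hydroxide opens the aryl lactone to give the acid and the C5 phenol, whose phenoxide lowers C3–H acidity and protects C2 and C3 during hydrolysis.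

**Compound list**
1 | 2,4,6-trimethoxybenzaldehyde | COc1cc(OC)c(C=O)c(OC)c1 | starting material
2 | 2,6-dihydroxy-4-methoxybenzaldehyde | COc1cc(O)c(C=O)c(O)c1 | intermediate
3 | 1-bromo-3-methylbut-2-ene (prenyl bromide) | CC(C)=CCBr | starting material
4 | 2,6-dihydroxy-4-methoxy-3-(3-methylbut-2-en-1-yl)benzaldehyde | COc1cc(O)c(C=O)c(O)c1CC=C(C)C | intermediate
5 | (E)-hex-2-enal | CCC/C=C/C=O | starting material
6 | (4R)-7-hydroxy-5-methoxy-6-(3-methylbut-2-en-1-yl)-2-oxo-4-propyl-3,4-dihydro-2H-chromene-8-carbaldehyde | CCC[C@@H]1CC(=O)Oc2c(C=O)c(O)c(CC=C(C)C)c(OC)c21 | intermediate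
7 | (R)-but-3-en-2-ol | C[C@@H](O)C=C | starting material
8 | (4R)-7-[(2S)-but-3-en-2-yloxy]-5-methoxy-6-(3-methylbut-2-en-1-yl)-2-oxo-4-propyl-3,4-dihydro-2H-chromene-8-carbaldehyde | CCC[C@@H]1CC(=O)Oc2c(C=O)c(O[C@@H](C)C=C)c(CC=C(C)C)c(OC)c21 | intermediate
9 | (4R,8S,9S)-5-methoxy-8,9-dimethyl-6-(3-methylbut-2-en-1-yl)-4-propyl-3,4,8,9-tetrahydro-2H,10H-pyrano[2,3-f]chromene-2,10-dione | CCC[C@@H]1CC(=O)Oc2c3c(O[C@@H](C)[C@H](C)C3=O)c(CC=C(C)C)c(OC)c21 | intermediate (not isolated)
10 | (3R)-3-[(2S,3S)-5-hydroxy-7-methoxy-2,3-dimethyl-8-(3-methylbut-2-en-1-yl)-4-oxo-3,4-dihydro-2H-chromen-6-yl]hexanoic acid | CCC[C@H](CC(=O)O)c1c(O)c2c(c(CC=C(C)C)c1OC)O[C@@H](C)[C@H](C)C2=O | target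

**Totals**
Total step count: 5. Longest linear sequence: 5 steps (1 → 2 → 4 → 6 → 8 → 10).

**Three steps most likely to fail**

Step 5 is the riskiest. The aldehyde sits between two ortho oxygens on a hexasubstituted ring, so carbene addition may be slow. Prolonged base and heat could also erode C2 through retro-oxa-Michael opening or ionisation of the allylic aryl ether. The trans:cis ratio at C3 may be only moderate, in which case the minor cis acid is removed from 10 by chromatography or crystallisation. Fallback: set out from 8 and replace the carbene-bound acyl anion by a free acyl radical. With tert-dodecanethiol (0.3 equiv) and 1,1'-azobis(cyclohexane-1-carbonitrile) (0.3 equiv, added in portions) in chlorobenzene at 110 °C, the thiyl radical abstracts the formyl hydrogen. The nucleophilic aroyl radical then closes 6-exo onto the internal alkene carbon, and the primary radical takes hydrogen back from the thiol. Brief Et3N treatment settles C3 to trans. This comes back to the route at 9, which is opened with LiOH as in step 5 to give 10.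

Step 3 is second. The acyl azolium may simply O-acylate a phenol, the carbene or oxidant may engage the aryl aldehyde, and a β-alkyl enal may give lower ee than β-aryl ones. Fallback: set out from 4 and 5 and use iminium activation instead of an acyl azolium. With 2-[diphenyl(trimethylsilyloxy)methyl]pyrrolidine (20 mol%, the antipode that gives 4R) and PhCO2H in toluene at 0 °C, Friedel–Crafts-type conjugate addition and hemiacetal closure give the lactol (4R)-2,7-dihydroxy-5-methoxy-6-(3-methylbut-2-en-1-yl)-4-propyl-3,4-dihydro-2H-chromene-8-carbaldehyde F1 as a mixture of C2 epimers. Pyridinium chlorochromate [C5H5NH][CrO3Cl] with NaOAc in CH2Cl2 oxidises it to the lactone, coming back to the route at 6.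

Step 4 is third. The phenol is flanked on both sides, and a secondary allylic alcohol can leak through SN2' to the achiral linear crotyl ether or lose ee. Fallback: set out from 6 and let a catalyst rather than the chiral alcohol set the ether centre. (E)-But-2-en-1-ol and methyl chloroformate with pyridine give (E)-but-2-en-1-yl methyl carbonate F2. Pd2(dba)3·CHCl3 (zerovalent palladium, 2.5 mol%) with N,N'-(cyclohexane-1,2-diyl)bis[2-(diphenylphosphanyl)benzamide] (7.5 mol%, the antipode that gives the S ether) in CH2Cl2 at rt then joins 6 and F2 by asymmetric allylic etherification at the branched terminus, coming back to the route at 8.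

**Further compounds**
F0 | step 5 | none | none
F1 | step 3 | (4R)-2,7-dihydroxy-5-methoxy-6-(3-methylbut-2-en-1-yl)-4-propyl-3,4-dihydro-2H-chromene-8-carbaldehyde (C2 epimers) | CCC[C@@H]1CC(O)Oc2c(C=O)c(O)c(CC=C(C)C)c(OC)c21
F2 | step 4 | (E)-but-2-en-1-yl methyl carbonate | C/C=C/COC(=O)OC
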